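**Retrosynthetic overview**

1. Target 13 ⇐ 4-bromo derivative 12 (C–Br to C–H) ⇐ one-carbon ring expansion of cyclopentene oxide 8: C4 is inserted as CBr2 between the two alkene carbons of 8 (future C3 and C5).
2. Opening of the resulting dibromocyclopropane gives an allyl cation that the C2 benzoate captures at C3; hydrolysis leaves C3–OBz cis to a free C2–OH.
3. 8 ⇐ dehydration of alcohol 7 ⇐ epoxide 6 ⇐ dibenzoate 5 ⇐ cis-diol 4 ⇐ Morita–Baylis–Hillman adduct 3 ⇐ (R)-4-silyloxycyclopentenone 1 + formaldehyde 2. The silyloxy stereocenter of 1 relays all stereochemistry and is then erased.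
4. Ring order: the five-membered ring arrives with 1 (a temporary ring size), the epoxide is closed in step 4, and the six-membered carbocycle is formed last, in step 7. The cyclopropane and acyloxonium rings of step 7 are opened again within that step.
5. Enabling feature: the cyclohex-2-enyl ester unit C3(OBz)–C4=C5, which is the product pattern of a cyclopropyl-to-allyl cation opening, sits next to the cis C2–O. The C1–O7–C6 epoxide is a spectator set beforehand.

Key step: step 7

Remark: locants in the overview, in the Why line of step 7 and in the fallbacks are those of the target's 7-oxabicyclo[4.1.0]hept-4-ene core. Phenyl(tribromomethyl)mercury is taken as purchasable; it is otherwise made in one step from PhHgCl, CHBr3 and KOC(CH3)3.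

**Step 1**
Reactants: 1 (4R)-4-[(tert-butyldimethylsilyl)oxy]cyclopent-2-en-1-one; 2 formaldehyde
Product: 3 (4R)-4-[(tert-butyldimethylsilyl)oxy]-2-(hydroxymethyl)cyclopent-2-en-1-one
Conditions: 37% aq. HCHO, imidazole (cat.), THF–H2O, rt
Reagents that add atoms: none
Why: Morita–Baylis–Hillman hydroxymethylation of a cyclic enone under imidazole catalysis has close precedent; the C4 stereocenter is untouched and no new one forms.

**Step 2**
Reactants: 3 (4R)-4-[(tert-butyldimethylsilyl)oxy]-2-(hydroxymethyl)cyclopent-2-en-1-one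
Product: 4 (1S,4R)-4-[(tert-butyldimethylsilyl)oxy]-2-(hydroxymethyl)cyclopent-2-en-1-ol (1,4-cis)
Conditions: NaBH4, CeCl3·7H2O, MeOH, −78 → −40 °C
Reagents that add atoms: none
Why: Luche 1,2-reduction; hydride should add to the carbonyl face anti to the C4 silyloxy group, placing the new C1 hydroxyl cis to it.

**Step 3**
Reactants: 4 (1S,4R)-4-[(tert-butyldimethylsilyl)oxy]-2-(hydroxymethyl)cyclopent-2-en-1-ol
Product: 5 (1S,4R)-2-[(benzoyloxy)methyl]-4-[(tert-butyldimethylsilyl)oxy]cyclopent-2-en-1-yl benzoate
Conditions: BzCl, pyridine, DMAP (cat.), CH2Cl2, 0 °C → rt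
Reagents that add atoms: benzoyl chloride, O=C(Cl)c1ccccc1
Why: DMAP-catalysed esterification of the primary and the secondary allylic hydroxyl installs both benzoates of the target in one operation; no stereocenter is involved.

**Step 4**
Reactants: 5 (1S,4R)-2-[(benzoyloxy)methyl]-4-[(tert-butyldimethylsilyl)oxy]cyclopent-2-en-1-yl benzoate
Product: 6 [(1R,2S,4R,5S)-2-(benzoyloxy)-4-[(tert-butyldimethylsilyl)oxy]-6-oxabicyclo[3.1.0]hexan-1-yl]methyl benzoate (epoxide trans to the benzoate and to the silyl ether)
Conditions: mCPBA, ClCH2CH2Cl, rt → 50 °C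
Reagents that add atoms: 3-chloroperoxybenzoic acid (mCPBA), OOC(=O)c1cccc(Cl)c1
Why: Prilezhaev epoxidation of the trisubstituted alkene; the peracid should approach anti to the two cis-disposed allylic substituents, which sets both epoxide stereocenters trans to the ring benzoate.

**Step 5**
Reactants: 6 [(1R,2S,4R,5S)-2-(benzoyloxy)-4-[(tert-butyldimethylsilyl)oxy]-6-oxabicyclo[3.1.0]hexan-1-yl]methyl benzoate
Product: 7 [(1R,2S,4R,5S)-2-(benzoyloxy)-4-hydroxy-6-oxabicyclo[3.1.0]hexan-1-yl]methyl benzoate
Conditions: Bu4NF, AcOH (1:1), THF, 0 °C → rt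
Reagents that add atoms: none
Why: fluoride-mediated desilylation, buffered with acetic acid so that neither benzoyl migration nor Payne rearrangement of the trans-epoxy alcohol is promoted.

**Step 6**
Reactants: 7 [(1R,2S,4R,5S)-2-(benzoyloxy)-4-hydroxy-6-oxabicyclo[3.1.0]hexan-1-yl]methyl benzoate
Product: 8 [(1S,2S,5S)-2-(benzoyloxy)-6-oxabicyclo[3.1.0]hex-3-en-1-yl]methyl benzoate (epoxide trans to the C2 benzoate)
Conditions: Martin sulfurane Ph2S[OC(CF3)2Ph]2, CH2Cl2, rt
Reagents that add atoms: none
Why: Martin sulfurane dehydration by alkoxysulfonium formation and anti-elimination; only the CH2 carbon offers an anti-periplanar hydrogen (the epoxide C–H is syn), so the alkene forms away from the epoxide and the relay stereocenter is erased.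

**Step 7**
Reactants: 8 [(1S,2S,5S)-2-(benzoyloxy)-6-oxabicyclo[3.1.0]hex-3-en-1-yl]methyl benzoate; 9 phenyl(tribromomethyl)mercury
Product: 12 [(1R,2S,3R,6S)-3-(benzoyloxy)-4-bromo-2-hydroxy-7-oxabicyclo[4.1.0]hept-4-en-1-yl]methyl benzoate, via dibromocyclopropane adduct 10 (not isolated), via acyloxonium triflate 11 (not isolated)
Conditions: PhHgCBr3, PhH, 80 °C; filter off PhHgBr, no purification; then AgOSO2CF3, 2,6-di-tert-butyl-4-methylpyridine, ClCH2CH2Cl, 25 → 50 °C; then H2O
Reagents that add atoms: water, O
Why: Thermal CBr2 transfer from 9 to the alkene of 8 gives 10; silver ion then removes the bromine syn to the five-membered ring with concerted disrotatory 2π-electrocyclic cleavage of the internal cyclopropane bond, and the resulting 2-bromocyclohexenyl cation is captured by the vicinal benzoate carbonyl as the cis-fused acyloxonium 11, whose hemi-orthoester collapses to 12 on adding water. The closest known reaction type is the dihalocarbene insertion and silver-promoted electrocyclic ring expansion of cyclopentene-derived 6,6-dibromobicyclo[3.1.0]hexanes with nucleophilic capture, joined here to neighbouring acyloxy participation of the Woodward–Prévost kind. The cyclopropane closes by cheletropic [2+1] addition, the six-membered carbocycle arises by one-carbon ring expansion (cleavage of the zero bridge) and not by cyclisation, and the transient dioxolanylium closes by five-membered neighbouring-group attack and is reopened by water. The new C3–O stereocenter is set cis to C2–O because the five-membered acyloxonium can only be cis-fused, so the C2 stereocenter controls it; the cyclopropane stereocenters are erased, so either face of carbene addition converges. The step needs ionisation of C–Br and not of the epoxide (silver halophilicity, hindered-pyridine buffer), capture at C3 and not C5 (only C3 is within reach of the benzoate and C5 is deactivated by the adjacent epoxide), and collapse to the C3 ester (C3–O is pseudo-axial through allylic strain with C4–Br, and the axial oxygen should keep the acyl group).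

**Step 8**
Reactants: 12 [(1R,2S,3R,6S)-3-(benzoyloxy)-4-bromo-2-hydroxy-7-oxabicyclo[4.1.0]hept-4-en-1-yl]methyl benzoate
Product: 13 [(1R,2S,3S,6S)-3-(benzoyloxy)-2-hydroxy-7-oxabicyclo[4.1.0]hept-4-en-1-yl]methyl benzoate
Conditions: Bu3SnH, AIBN (cat.), PhH, 80 °C
Reagents that add atoms: none
Why: radical-chain hydrodebromination of a vinyl bromide with tin hydride; the sigma-type vinyl radical at C4 is orthogonal to the allylic C–O bonds and should be quenched by Sn–H before any rearrangement, leaving all stereocenters untouched.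

**Compound list**

1 | (4R)-4-[(tert-butyldimethylsilyl)oxy]cyclopent-2-en-1-one | O=C1C=C[C@H](O[Si](C)(C)C(C)(C)C)C1 | starting material
2 | formaldehyde | C=O | starting material
3 | (4R)-4-[(tert-butyldimethylsilyl)oxy]-2-(hydroxymethyl)cyclopent-2-en-1-one | O=C1C(CO)=C[C@H](O[Si](C)(C)C(C)(C)C)C1 | intermediate
4 | (1S,4R)-4-[(tert-butyldimethylsilyl)oxy]-2-(hydroxymethyl)cyclopent-2-en-1-ol | O[C@@H]1C(CO)=C[C@H](O[Si](C)(C)C(C)(C)C)C1 | intermediate
5 | (1S,4R)-2-[(benzoyloxy)methyl]-4-[(tert-butyldimethylsilyl)oxy]cyclopent-2-en-1-yl benzoate | O=C(O[C@@H]1C(COC(=O)c2ccccc2)=C[C@H](O[Si](C)(C)C(C)(C)C)C1)c1ccccc1 | intermediate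
6 | [(1R,2S,4R,5S)-2-(benzoyloxy)-4-[(tert-butyldimethylsilyl)oxy]-6-oxabicyclo[3.1.0]hexan-1-yl]methyl benzoate | O=C(O[C@@H]1[C@@]2(COC(=O)c3ccccc3)O[C@H]2[C@H](O[Si](C)(C)C(C)(C)C)C1)c1ccccc1 | intermediate
7 | [(1R,2S,4R,5S)-2-(benzoyloxy)-4-hydroxy-6-oxabicyclo[3.1.0]hexan-1-yl]methyl benzoate | O=C(O[C@@H]1[C@@]2(COC(=O)c3ccccc3)O[C@H]2[C@H](O)C1)c1ccccc1 | intermediate
8 | [(1S,2S,5S)-2-(benzoyloxy)-6-oxabicyclo[3.1.0]hex-3-en-1-yl]methyl benzoate | O=C(O[C@@H]1[C@@]2(COC(=O)c3ccccc3)O[C@H]2C=C1)c1ccccc1 | intermediate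
9 | phenyl(tribromomethyl)mercury | BrC(Br)(Br)[Hg]c1ccccc1 | starting material
10 | [5-(benzoyloxy)-7,7-dibromo-3-oxatricyclo[4.1.0.0(2,4)]heptan-4-yl]methyl benzoate, cyclopropane drawn anti to the ring benzoate (either face converges) | O=C(O[C@@H]1[C@@]2(COC(=O)c3ccccc3)O[C@H]2[C@H]2C(Br)(Br)[C@@H]12)c1ccccc1 | intermediate (not isolated)
11 | cis-fused 2-phenyl-1,3-dioxolan-2-ylium triflate bridging O2 and O3 of the ring-expanded 4-bromo-cyclohexene oxide | C1(c2ccccc2)=[O+][C@H]2C(Br)=C[C@@H]3O[C@]3(COC(=O)c3ccccc3)[C@H]2O1.[O-]S(=O)(=O)C(F)(F)F | intermediate (not isolated)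
12 | [(1R,2S,3R,6S)-3-(benzoyloxy)-4-bromo-2-hydroxy-7-oxabicyclo[4.1.0]hept-4-en-1-yl]methyl benzoate | O=C(OC[C@]12O[C@H]1C=C(Br)[C@H](OC(=O)c1ccccc1)[C@@H]2O)c1ccccc1 | intermediate
13 | [(1R,2S,3S,6S)-3-(benzoyloxy)-2-hydroxy-7-oxabicyclo[4.1.0]hept-4-en-1-yl]methyl benzoate | O=C(OC[C@]12O[C@H]1C=C[C@H](OC(=O)c1ccccc1)[C@@H]2O)c1ccccc1 | target

**Step count and risks**

Total steps: 8. Longest linear sequence: 8 steps (1 → 13).

Steps most likely to fail:

Step 7. Carbene transfer to an alkene deactivated by two allylic C–O bonds may be slow, silver-assisted ionisation of the allylic epoxide may compete with C–Br ionisation, and the hemi-orthoester may collapse without regiocontrol. The fallback sets out from 8 and comes back at 12, separating the events and avoiding silver. The dibromocyclopropane 10 is isolated after the carbene transfer and heated in toluene at about 100 °C, so that thermal electrocyclic opening with ion-pair return gives [2-(benzoyloxy)-3,4-dibromo-7-oxabicyclo[4.1.0]hept-4-en-1-yl]methyl benzoate, the allylic bromide F1 (the known isomerisation of 6,6-dibromobicyclo[3.1.0]hexanes to 2,3-dibromocyclohexenes). F1 is then solvolysed in wet acetone with 2,6-lutidine, where the allylic bromide is displaced with anchimeric assistance of the C2 benzoate through 11, and buffered hydrolysis gives 12.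

Step 8. Stannyl radicals may add to the vinyl epoxide and open it, or halogen abstraction from the hindered vinyl bromide may be incomplete. The fallback sets out from 10 (isolated) and comes back at 13, removing the surplus bromine before the vinyl epoxide exists. One equivalent of Bu3SnH (Et3B, air, low temperature) should reduce the less hindered exo C–Br to give [5-(benzoyloxy)-7-endo-bromo-3-oxatricyclo[4.1.0.0(2,4)]heptan-4-yl]methyl benzoate, the endo monobromide F2. AgOSO2CF3 with the hindered pyridine then expands the ring through the bromine-free acyloxonium triflate F3, and water gives 13 directly.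

Step 4. The trisubstituted alkene carries three allylic C–O bonds and may react too slowly with the peracid, with loss of facial selectivity on forcing. The fallback sets out from 3 and comes back at 8, placing the epoxide by nucleophilic epoxidation at the enone stage. H2O2 and NaOH in MeOH at 0 °C should give the epoxy ketone 4-[(tert-butyldimethylsilyl)oxy]-1-(hydroxymethyl)-6-oxabicyclo[3.1.0]hexan-2-one F4, with the epoxide trans to the silyl ether. BzCl and pyridine give its benzoate F5, and DBU eliminates the silanol by E1cB to give (2-oxo-6-oxabicyclo[3.1.0]hex-3-en-1-yl)methyl benzoate, the epoxy enone F6. Luche reduction (NaBH4, CeCl3·7H2O), with hydride anti to the epoxide, should give the cis-epoxy alcohol F7, and Mitsunobu inversion with benzoic acid (PPh3, DIAD) gives 8.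

**Further compounds**

F1 | step 7 | [2-(benzoyloxy)-3,4-dibromo-7-oxabicyclo[4.1.0]hept-4-en-1-yl]methyl benzoate (C3 bromide drawn trans to the C2 benzoate) | O=C(OC[C@]12O[C@H]1C=C(Br)[C@@H](Br)[C@@H]2OC(=O)c1ccccc1)c1ccccc1
F2 | step 8 | [5-(benzoyloxy)-7-endo-bromo-3-oxatricyclo[4.1.0.0(2,4)]heptan-4-yl]methyl benzoate | O=C(O[C@@H]1[C@@]2(COC(=O)c3ccccc3)O[C@H]2[C@H]2[C@@H](Br)[C@@H]12)c1ccccc1
F3 | step 8 | bromine-free cis-fused 2-phenyl-1,3-dioxolan-2-ylium triflate | C1(c2ccccc2)=[O+][C@H]2C=C[C@@H]3O[C@]3(COC(=O)c3ccccc3)[C@H]2O1.[O-]S(=O)(=O)C(F)(F)F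
F4 | step 4 | 4-[(tert-butyldimethylsilyl)oxy]-1-(hydroxymethyl)-6-oxabicyclo[3.1.0]hexan-2-one (epoxide trans to the silyl ether) | O=C1[C@@]2(CO)O[C@H]2[C@H](O[Si](C)(C)C(C)(C)C)C1
F5 | step 4 | {4-[(tert-butyldimethylsilyl)oxy]-2-oxo-6-oxabicyclo[3.1.0]hexan-1-yl}methyl benzoate | O=C1[C@@]2(COC(=O)c3ccccc3)O[C@H]2[C@H](O[Si](C)(C)C(C)(C)C)C1
F6 | step 4 | (2-oxo-6-oxabicyclo[3.1.0]hex-3-en-1-yl)methyl benzoate | O=C1[C@@]2(COC(=O)c3ccccc3)O[C@H]2C=C1
F7 | step 4 | (2-hydroxy-6-oxabicyclo[3.1.0]hex-3-en-1-yl)methyl benzoate, hydroxyl cis to the epoxide oxygen | O[C@H]1[C@@]2(COC(=O)c3ccccc3)O[C@H]2C=C1
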